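**Retrosynthetic overview**

1. Target 27 is a cyclohexene labelled C1 (secondary carbinol, S), C2=C3, C4, C5 (tertiary carbinol carrying the C16 chain, S) and C6; the two hydroxyls are cis.
2. The strategy rests on C6, a lone CH2 between the two oxygen-bearing ring carbons C1 and C5. Cutting C1–C6 turns C5–O plus C6 into an enantiopure 2,2-disubstituted epoxide and C1 into a 2-lithio-1,3-dithiane tethered through C2–C4 (16 → 18).
3. After ring closure: dithiane → C1 ketone, Saegusa–Ito oxidation → C2=C3 enone, hydroxyl-directed reduction, then Mitsunobu inversion → cis C1–OH.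
4. Before ring closure: 16 from diol 14 (tosylate closed by the tertiary alkoxide); the diol from Cu-catalysed opening of Sharpless epoxy alcohol 11 by Grignard reagent 12; 11 from 2-methylprop-2-en-1-ol and 2-(2-bromoethyl)-1,3-dioxolane; 12 via a Z-selective Wittig reaction.
5. Ring order: oxirane (steps 5 and 8, consumed), 1,3-dithiane (step 7, auxiliary), then the only ring of the target, the six-membered carbocycle, in step 9.

Key step: step 9

Remark: a boron chelate of the Narasaka–Prasad type would have to bridge the axial C5 oxygen and the C1 carbonyl oxygen across the ring, which the ring geometry does not allow, so the cis-diol is reached by internal hydride delivery (trans) followed by SN2 inversion.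

Assumption: the enantiomeric purity set in step 5 is taken to reach 27 unchanged, since no later step breaks a bond at C5.

**Route**

Step 1
Reactants: 1 11-bromoundecan-1-ol
Product: 2 11-bromoundecanal
Conditions: (2,2,6,6-tetramethylpiperidin-1-yl)oxyl (10 mol%), PhI(OAc)2 (1.1 equiv), CH2Cl2, rt
Reagents that add atoms: none
Why: Oxoammonium-mediated alcohol oxidation stops at the aldehyde in anhydrous CH2Cl2 and leaves the primary bromide untouched.

Step 2
Reactants: 3 (4-bromobutyl)benzene
Product: 4 triphenyl(4-phenylbutyl)phosphonium bromide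
Conditions: PPh3, MeCN, reflux
Reagents that add atoms: triphenylphosphine, c1ccc(cc1)P(c1ccccc1)c1ccccc1
Why: SN2 quaternisation of the phosphine by a primary alkyl bromide gives the Wittig salt.

Step 3
Reactants: 4 triphenyl(4-phenylbutyl)phosphonium bromide; 2 11-bromoundecanal
Product: 6 [(4Z)-15-bromopentadec-4-en-1-yl]benzene, via phosphonium ylide 5 (not isolated)
Conditions: NaN(SiMe3)2, THF, −78 °C; then 2, −78 °C → rt
Reagents that add atoms: none
Why: Wittig olefination with a non-stabilised ylide under lithium-free conditions is kinetically Z-selective, and the aldehyde should react with the ylide far faster than the primary bromide does.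

Step 4
Reactants: 7 2-methylprop-2-en-1-ol; 8 2-(2-bromoethyl)-1,3-dioxolane
Product: 10 5-(1,3-dioxolan-2-yl)-2-methylidenepentan-1-ol, via allyl dianion 9 (not isolated)
Conditions: n-BuLi (2.2 equiv), TMEDA, Et2O, 0 °C → rt; then 8, THF, −78 °C → rt; H2O
Reagents that add atoms: none
Why: Allylic lithiation of the lithium alkoxide gives the O,C-dianion, whose carbanion centre is alkylated by the primary bromide in an SN2 reaction while the alkoxide stays unreactive.

Step 5
Reactants: 10 5-(1,3-dioxolan-2-yl)-2-methylidenepentan-1-ol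
Product: 11 {(2S)-2-[3-(1,3-dioxolan-2-yl)propyl]oxiran-2-yl}methanol
Conditions: Ti(OiPr)4 (10 mol%), L-(+)-diisopropyl tartrate (12 mol%), t-BuOOH (2 equiv), 4 Å molecular sieves, CH2Cl2, −20 °C
Reagents that add atoms: tert-butyl hydroperoxide, CC(C)(C)OO
Why: Katsuki–Sharpless asymmetric epoxidation of a 2-substituted allylic alcohol, in which the L-(+)-tartrate ligand should direct oxygen to the alkene face that makes the quaternary carbon (future C5) S.

Step 6
Reactants: 11 {(2S)-2-[3-(1,3-dioxolan-2-yl)propyl]oxiran-2-yl}methanol; 6 [(4Z)-15-bromopentadec-4-en-1-yl]benzene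
Product: 13 (2S,14Z)-2-[3-(1,3-dioxolan-2-yl)propyl]-18-phenyloctadec-14-ene-1,2-diol, via Grignard reagent 12 (not isolated)
Conditions: 6, Mg, THF, rt (gives 12, 2.2 equiv); then 11, CuI (10 mol%), THF, −30 → 0 °C; H2O
Reagents that add atoms: none
Why: Copper-catalysed SN2 opening of the epoxide by the Grignard reagent occurs at the unsubstituted CH2 because the other carbon is fully substituted, so the C–O bond at the stereocentre and its configuration are retained (one equivalent of 12 is consumed by the hydroxyl group).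

Step 7
Reactants: 13 (2S,14Z)-2-[3-(1,3-dioxolan-2-yl)propyl]-18-phenyloctadec-14-ene-1,2-diol
Product: 14 (2S,14Z)-2-[3-(1,3-dithian-2-yl)propyl]-18-phenyloctadec-14-ene-1,2-diol
Conditions: HS(CH2)3SH (1.2 equiv), BF3·OEt2, CH2Cl2, −20 → 0 °C, argon, dark
Reagents that add atoms: propane-1,3-dithiol, SCCCS
Why: Lewis-acid-promoted transthioacetalisation, in which the oxocarbenium ion from the dioxolane is captured by the dithiol to give the thermodynamically favoured 1,3-dithiane (any bicyclic acetal formed with the diol should be funnelled to the same product).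

Step 8
Reactants: 14 (2S,14Z)-2-[3-(1,3-dithian-2-yl)propyl]-18-phenyloctadec-14-ene-1,2-diol
Product: 16 2-(3-{(2S)-2-[(12Z)-16-phenylhexadec-12-en-1-yl]oxiran-2-yl}propyl)-1,3-dithiane, via primary tosylate 15 (not isolated)
Conditions: NaH (2.5 equiv), N-tosylimidazole (1.05 equiv), THF, 0 °C → rt
Reagents that add atoms: none
Why: The primary alkoxide is sulfonylated selectively and the neighbouring tertiary alkoxide displaces the tosylate (intramolecular Williamson reaction), so the stereocentre keeps its C–O bond and configuration while the former CH2OH carbon becomes the epoxide CH2 (future C6).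

Step 9
Reactants: 16 2-(3-{(2S)-2-[(12Z)-16-phenylhexadec-12-en-1-yl]oxiran-2-yl}propyl)-1,3-dithiane
Product: 18 (8S)-8-[(12Z)-16-phenylhexadec-12-en-1-yl]-1,5-dithiaspiro[5.5]undecan-8-ol, via lithiated dithiane 17 (not isolated)
Conditions: t-BuLi (1.1 equiv), THF–HMPA (10:1), −78 °C, then → −20 °C; H2O
Reagents that add atoms: none
Why: t-BuLi with HMPA removes the C2–H of the 2-alkyl-1,3-dithiane within minutes at −78 °C, and the sulfur-stabilised carbanion (future C1) then attacks the unsubstituted epoxide carbon (future C6) in an intramolecular SN2 opening that forms C1–C6 and releases the C5 alkoxide. The closest known reaction type is the alkylation of 2-lithio-1,3-dithianes by epoxides (Corey–Seebach umpolung) in its intramolecular form, a relative of epoxynitrile cyclisations. The six-membered carbocycle closes in the endo mode of epoxide opening: both epoxide carbons become ring members and the C5 oxygen ends up exocyclic, whereas the exo mode would need attack at C5 and give a five-membered ring. No new stereocentre is formed, because the C5–O bond is not touched and the configuration set in step 5 is carried into the ring, while the spiro dithiane carbon is not stereogenic. Regioselectivity for C6 over C5 is secured by the fully substituted C5, which cannot undergo SN2 attack; chemoselectivity for metalation over addition of the base to the epoxide is secured by fast deprotonation with the hindered base at −78 °C before the mixture is warmed.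

Step 10
Reactants: 18 (8S)-8-[(12Z)-16-phenylhexadec-12-en-1-yl]-1,5-dithiaspiro[5.5]undecan-8-ol
Product: 19 triethyl({(8S)-8-[(12Z)-16-phenylhexadec-12-en-1-yl]-1,5-dithiaspiro[5.5]undecan-8-yl}oxy)silane
Conditions: Et3SiOTf, 2,6-lutidine, CH2Cl2, −78 → 0 °C
Reagents that add atoms: triethylsilyl trifluoromethanesulfonate, CC[Si](CC)(CC)OS(=O)(=O)C(F)(F)F
Why: Silylation of the hindered tertiary alcohol with a silyl triflate masks the future β-hydroxy ketone, so that retro-aldol cleavage or dehydration, which would erase C5, cannot occur once the carbonyl is unveiled.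

Step 11
Reactants: 19 triethyl({(8S)-8-[(12Z)-16-phenylhexadec-12-en-1-yl]-1,5-dithiaspiro[5.5]undecan-8-yl}oxy)silane
Product: 20 (3S)-3-[(12Z)-16-phenylhexadec-12-en-1-yl]-3-[(triethylsilyl)oxy]cyclohexan-1-one
Conditions: MeI (excess), CaCO3, MeCN–H2O (9:1), 45 °C
Reagents that add atoms: water, O
Why: S-Methylation of the dithiane gives a sulfonium ion that is hydrolysed to the ketone under CaCO3-buffered neutral conditions, which should spare the silyl ether and the Z-olefin.

Step 12
Reactants: 20 (3S)-3-[(12Z)-16-phenylhexadec-12-en-1-yl]-3-[(triethylsilyl)oxy]cyclohexan-1-one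
Product: 22 trimethyl({(5S)-5-[(12Z)-16-phenylhexadec-12-en-1-yl]-5-[(triethylsilyl)oxy]cyclohex-1-en-1-yl}oxy)silane, via lithium enolate 21 (not isolated)
Conditions: LiN(iPr)2 (1.2 equiv), THF, −78 °C; then Me3SiCl, −78 → 0 °C
Reagents that add atoms: chlorotrimethylsilane, C[Si](C)(C)Cl
Why: Kinetic deprotonation removes a proton from C2 (flanked by a CH2) rather than from C6 (flanked by the fully substituted C5), and O-silylation fixes the C1=C2 enol ether.

Step 13
Reactants: 22 trimethyl({(5S)-5-[(12Z)-16-phenylhexadec-12-en-1-yl]-5-[(triethylsilyl)oxy]cyclohex-1-en-1-yl}oxy)silane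
Product: 23 (5S)-5-[(12Z)-16-phenylhexadec-12-en-1-yl]-5-[(triethylsilyl)oxy]cyclohex-2-en-1-one
Conditions: Pd(OAc)2 (1.1 equiv), MeCN, rt
Reagents that add atoms: none
Why: Saegusa–Ito oxidation, in which the enol ether is converted into an enolate of divalent palladium and β-hydride elimination of the C3–H gives the C2=C3 enone.

Step 14
Reactants: 23 (5S)-5-[(12Z)-16-phenylhexadec-12-en-1-yl]-5-[(triethylsilyl)oxy]cyclohex-2-en-1-one
Product: 24 (5S)-5-hydroxy-5-[(12Z)-16-phenylhexadec-12-en-1-yl]cyclohex-2-en-1-one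
Conditions: HF·pyridine, pyridine, THF, 0 °C → rt
Reagents that add atoms: none
Why: Fluoride-mediated Si–O cleavage under buffered, base-free conditions frees the tertiary alcohol without exposing the β-hydroxy enone to retro-aldol cleavage or aromatising elimination.

Step 15
Reactants: 24 (5S)-5-hydroxy-5-[(12Z)-16-phenylhexadec-12-en-1-yl]cyclohex-2-en-1-one
Product: 25 (1S,3R)-1-[(12Z)-16-phenylhexadec-12-en-1-yl]cyclohex-4-ene-1,3-diol (ring atoms C5 and C1; hydroxyls trans)
Conditions: Me4NBH(OAc)3 (5 equiv), MeCN–AcOH (1:1), −30 °C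
Reagents that add atoms: none
Why: Hydroxyl-directed (Evans–Saksena) 1,2-reduction, in which the C5–OH exchanges onto boron and the resulting alkoxyborohydride delivers hydride intramolecularly to C1 from the face of the C5 oxygen, which should set C1 as R with its hydroxyl trans to the C5 hydroxyl.

Step 16
Reactants: 25 (1S,3R)-1-[(12Z)-16-phenylhexadec-12-en-1-yl]cyclohex-4-ene-1,3-diol
Product: 26 (1S,5S)-5-hydroxy-5-[(12Z)-16-phenylhexadec-12-en-1-yl]cyclohex-2-en-1-yl 4-nitrobenzoate
Conditions: 4-nitrobenzoic acid, PPh3, DIAD, THF, 0 °C → rt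
Reagents that add atoms: 4-nitrobenzoic acid, OC(=O)c1ccc(cc1)[N+](=O)[O-]
Why: Mitsunobu reaction, in which only the secondary allylic hydroxyl is activated as an oxyphosphonium ion (the tertiary one is inert) and is displaced by the carboxylate in an SN2 step with inversion, turning C1 from R to S and placing its oxygen cis to the C5 hydroxyl.

Step 17
Reactants: 26 (1S,5S)-5-hydroxy-5-[(12Z)-16-phenylhexadec-12-en-1-yl]cyclohex-2-en-1-yl 4-nitrobenzoate
Product: 27 (1S,3S)-1-[(12Z)-16-phenylhexadec-12-en-1-yl]cyclohex-4-ene-1,3-diol (target)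
Conditions: K2CO3 (0.3 equiv), MeOH, 0 °C → rt
Reagents that add atoms: none
Why: Base-catalysed transesterification cleaves the electron-poor benzoate at the acyl carbon, so C1 keeps its S configuration and the cis-diol is released.

**Compound list**

1 | 11-bromoundecan-1-ol | OCCCCCCCCCCCBr | starting material
2 | 11-bromoundecanal | O=CCCCCCCCCCCBr | intermediate
3 | (4-bromobutyl)benzene | BrCCCCc1ccccc1 | starting material
4 | triphenyl(4-phenylbutyl)phosphonium bromide | [Br-].c1ccccc1CCCC[P+](c1ccccc1)(c1ccccc1)c1ccccc1 | intermediate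
5 | triphenyl(4-phenylbutylidene)phosphorane | c1ccccc1CCCC=P(c1ccccc1)(c1ccccc1)c1ccccc1 | intermediate (not isolated)
6 | [(4Z)-15-bromopentadec-4-en-1-yl]benzene | BrCCCCCCCCCC/C=C\CCCc1ccccc1 | intermediate
7 | 2-methylprop-2-en-1-ol | CC(=C)CO | starting material
8 | 2-(2-bromoethyl)-1,3-dioxolane | BrCCC1OCCO1 | starting material
9 | lithium 2-(lithiomethyl)prop-2-en-1-olate (dianion of 7) | [Li]CC(=C)CO[Li] | intermediate (not isolated)
10 | 5-(1,3-dioxolan-2-yl)-2-methylidenepentan-1-ol | C=C(CO)CCCC1OCCO1 | intermediate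
11 | {(2S)-2-[3-(1,3-dioxolan-2-yl)propyl]oxiran-2-yl}methanol | OC[C@@]1(CCCC2OCCO2)CO1 | intermediate
12 | [(11Z)-15-phenylpentadec-11-en-1-yl]magnesium bromide | Br[Mg]CCCCCCCCCC/C=C\CCCc1ccccc1 | intermediate (not isolated)
13 | (2S,14Z)-2-[3-(1,3-dioxolan-2-yl)propyl]-18-phenyloctadec-14-ene-1,2-diol | OC[C@@](O)(CCCC1OCCO1)CCCCCCCCCCC/C=C\CCCc2ccccc2 | intermediate
14 | (2S,14Z)-2-[3-(1,3-dithian-2-yl)propyl]-18-phenyloctadec-14-ene-1,2-diol | OC[C@@](O)(CCCC1SCCCS1)CCCCCCCCCCC/C=C\CCCc2ccccc2 | intermediate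
15 | (2S,14Z)-2-[3-(1,3-dithian-2-yl)propyl]-2-hydroxy-18-phenyloctadec-14-en-1-yl 4-methylbenzenesulfonate | Cc1ccc(cc1)S(=O)(=O)OC[C@@](O)(CCCC2SCCCS2)CCCCCCCCCCC/C=C\CCCc3ccccc3 | intermediate (not isolated)
16 | 2-(3-{(2S)-2-[(12Z)-16-phenylhexadec-12-en-1-yl]oxiran-2-yl}propyl)-1,3-dithiane | C1CSC(SC1)CCC[C@@]2(CCCCCCCCCCC/C=C\CCCc3ccccc3)CO2 | intermediate
17 | 2-lithio-2-(3-{(2S)-2-[(12Z)-16-phenylhexadec-12-en-1-yl]oxiran-2-yl}propyl)-1,3-dithiane | [Li]C1(SCCCS1)CCC[C@@]2(CCCCCCCCCCC/C=C\CCCc3ccccc3)CO2 | intermediate (not isolated)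
18 | (8S)-8-[(12Z)-16-phenylhexadec-12-en-1-yl]-1,5-dithiaspiro[5.5]undecan-8-ol | O[C@@]1(CCCCCCCCCCC/C=C\CCCc2ccccc2)CCCC2(SCCCS2)C1 | intermediate
19 | triethyl({(8S)-8-[(12Z)-16-phenylhexadec-12-en-1-yl]-1,5-dithiaspiro[5.5]undecan-8-yl}oxy)silane | CC[Si](CC)(CC)O[C@@]1(CCCCCCCCCCC/C=C\CCCc2ccccc2)CCCC2(SCCCS2)C1 | intermediate
20 | (3S)-3-[(12Z)-16-phenylhexadec-12-en-1-yl]-3-[(triethylsilyl)oxy]cyclohexan-1-one | CC[Si](CC)(CC)O[C@@]1(CCCCCCCCCCC/C=C\CCCc2ccccc2)CCCC(=O)C1 | intermediate
21 | lithium (5S)-5-[(12Z)-16-phenylhexadec-12-en-1-yl]-5-[(triethylsilyl)oxy]cyclohex-1-en-1-olate | CC[Si](CC)(CC)O[C@@]1(CCCCCCCCCCC/C=C\CCCc2ccccc2)CCC=C(O[Li])C1 | intermediate (not isolated)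
22 | trimethyl({(5S)-5-[(12Z)-16-phenylhexadec-12-en-1-yl]-5-[(triethylsilyl)oxy]cyclohex-1-en-1-yl}oxy)silane | CC[Si](CC)(CC)O[C@@]1(CCCCCCCCCCC/C=C\CCCc2ccccc2)CCC=C(O[Si](C)(C)C)C1 | intermediate
23 | (5S)-5-[(12Z)-16-phenylhexadec-12-en-1-yl]-5-[(triethylsilyl)oxy]cyclohex-2-en-1-one | CC[Si](CC)(CC)O[C@@]1(CCCCCCCCCCC/C=C\CCCc2ccccc2)CC=CC(=O)C1 | intermediate
24 | (5S)-5-hydroxy-5-[(12Z)-16-phenylhexadec-12-en-1-yl]cyclohex-2-en-1-one | O[C@@]1(CCCCCCCCCCC/C=C\CCCc2ccccc2)CC=CC(=O)C1 | intermediate
25 | (1S,3R)-1-[(12Z)-16-phenylhexadec-12-en-1-yl]cyclohex-4-ene-1,3-diol | O[C@H]1C=CC[C@@](O)(CCCCCCCCCCC/C=C\CCCc2ccccc2)C1 | intermediate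
26 | (1S,5S)-5-hydroxy-5-[(12Z)-16-phenylhexadec-12-en-1-yl]cyclohex-2-en-1-yl 4-nitrobenzoate | O=C(O[C@@H]1C=CC[C@@](O)(CCCCCCCCCCC/C=C\CCCc2ccccc2)C1)c1ccc(cc1)[N+](=O)[O-] | intermediate
27 | (1S,3S)-1-[(12Z)-16-phenylhexadec-12-en-1-yl]cyclohex-4-ene-1,3-diol | O[C@@H]1C=CC[C@@](O)(CCCCCCCCCCC/C=C\CCCc2ccccc2)C1 | target

**Step count and risks**

Total step count: 17. Longest linear sequence: 14 steps (steps 4–17 from 7; the chain branch, steps 1, 3 and 6–17 from 1, is equally long).

Steps most likely to fail: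

1. Step 9. t-BuLi may add to the epoxide or isomerise it before the dithiane is metalated, or the lithiated dithiane may decompose on warming before the endo ring closure takes place. The fallback builds the ring by two-fold alkylation of 1,3-dithiane, so that the epoxide is opened intermolecularly by an anion made before the epoxide is added and the ring is closed by an exo displacement. It sets out from dianion 9 (made from 7) and Grignard reagent 12 (made from 6) and comes back to the route at 18. Dianion 9 is alkylated with 2-chloroethyl trifluoromethanesulfonate to 2-(3-chloropropyl)prop-2-en-1-ol F1. Sharpless epoxidation under the conditions of step 5 gives [(2S)-2-(3-chloropropyl)oxiran-2-yl]methanol F2. CuI-catalysed opening with 12 as in step 6 gives (2S,14Z)-2-(3-chloropropyl)-18-phenyloctadec-14-ene-1,2-diol F3. NaH and N-tosylimidazole as in step 8 close (2S)-2-(3-chloropropyl)-2-[(12Z)-16-phenylhexadec-12-en-1-yl]oxirane F4. 2-Lithio-1,3-dithiane F5 (1,3-dithiane, n-BuLi, THF, −30 °C) opens F4 at its CH2 group to the lithium alkoxide of (4S,16Z)-1-chloro-4-[(1,3-dithian-2-yl)methyl]-20-phenylicos-16-en-4-ol F6. A second equivalent of n-BuLi with HMPA then metalates the dithiane again and closes the ring by 6-exo-tet displacement of chloride (Corey–Seebach annulation), giving 18 after aqueous work-up.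

2. Step 16. The carboxylate may attack C3 with allylic transposition, or the activated allylic alcohol may eliminate to a cyclohexadiene, so that clean inversion at C1 is not reached. The fallback sets C1 by reagent control on the silyl-protected enone; it sets out from 23 and comes back at 27. Reduction of 23 with (R)-2-methyl-CBS-oxazaborolidine and catecholborane (toluene, −78 °C) should deliver hydride to the Re face of C1, the C2=C3 arm acting as the larger carbonyl substituent. This should give (1S,5S)-5-[(12Z)-16-phenylhexadec-12-en-1-yl]-5-[(triethylsilyl)oxy]cyclohex-2-en-1-ol F9, and HF·pyridine as in step 14 then gives 27.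

3. Step 13. Palladium hydride released during the dehydrogenation may isomerise the remote Z-olefin, or the silyl enol ether may be hydrolysed back to the ketone before it is oxidised. The fallback is a metal-free selenoxide elimination; it sets out from 20 (through its lithium enolate 21 of step 12) and comes back at 23. Enolate 21 is trapped with PhSeBr at −78 °C to (5S)-5-[(12Z)-16-phenylhexadec-12-en-1-yl]-2-(phenylselanyl)-5-[(triethylsilyl)oxy]cyclohexan-1-one F7, a mixture of C2 epimers. NaIO4 (NaHCO3, aqueous THF–MeOH, 0 °C → rt) oxidises it to (5S)-2-(benzeneseleninyl)-5-[(12Z)-16-phenylhexadec-12-en-1-yl]-5-[(triethylsilyl)oxy]cyclohexan-1-one F8, which undergoes syn-elimination toward C3 and gives 23.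

Further compounds
F1 | step 9 | 2-(3-chloropropyl)prop-2-en-1-ol | C=C(CO)CCCCl
F2 | step 9 | [(2S)-2-(3-chloropropyl)oxiran-2-yl]methanol | OC[C@@]1(CCCCl)CO1
F3 | step 9 | (2S,14Z)-2-(3-chloropropyl)-18-phenyloctadec-14-ene-1,2-diol | OC[C@@](O)(CCCCl)CCCCCCCCCCC/C=C\CCCc1ccccc1
F4 | step 9 | (2S)-2-(3-chloropropyl)-2-[(12Z)-16-phenylhexadec-12-en-1-yl]oxirane | ClCCC[C@@]1(CCCCCCCCCCC/C=C\CCCc2ccccc2)CO1
F5 | step 9 | 2-lithio-1,3-dithiane | [Li]C1SCCCS1
F6 | step 9 | (4S,16Z)-1-chloro-4-[(1,3-dithian-2-yl)methyl]-20-phenylicos-16-en-4-ol | ClCCC[C@@](O)(CCCCCCCCCCC/C=C\CCCc1ccccc1)CC1SCCCS1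
F7 | step 13 | (5S)-5-[(12Z)-16-phenylhexadec-12-en-1-yl]-2-(phenylselanyl)-5-[(triethylsilyl)oxy]cyclohexan-1-one | CC[Si](CC)(CC)O[C@@]1(CCCCCCCCCCC/C=C\CCCc2ccccc2)CCC([Se]c2ccccc2)C(=O)C1
F8 | step 13 | (5S)-2-(benzeneseleninyl)-5-[(12Z)-16-phenylhexadec-12-en-1-yl]-5-[(triethylsilyl)oxy]cyclohexan-1-one | CC[Si](CC)(CC)O[C@@]1(CCCCCCCCCCC/C=C\CCCc2ccccc2)CCC([Se](=O)c2ccccc2)C(=O)C1
F9 | step 16 | (1S,5S)-5-[(12Z)-16-phenylhexadec-12-en-1-yl]-5-[(triethylsilyl)oxy]cyclohex-2-en-1-ol | O[C@@H]1C=CC[C@@](O[Si](CC)(CC)CC)(CCCCCCCCCCC/C=C\CCCc2ccccc2)C1
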